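Everything rests on the two bonds at C4a, the atom common to the indoline, piperidine and dihydrofuran rings. C4a is bonded to the piperidine methylene C4 and to the oxygen on C5' of ring A; as a ketone carbon it can serve as electrophile twice, first in a carbonyl olefination and then, as β-carbon of the resulting unsaturated lactam, in an oxa-Michael addition. One operation therefore closes the δ-lactam (C4=C4a) and the dihydrofuran (O–C4a) and sets C4a from C9a. The precursor is an (R)-2-aryl-2-(amidomethyl)indolin-3-one: N2 carries a phosphonoacetyl group, the aryl group is an N-tosyl 5-hydroxy-7-methoxyindol-4-yl unit, and N9–H stays free.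

Key step: step 13

Locants: β-carboline numbering C1 to C9a for the indoline–piperidine part; primed locants for the gramine indole, whose benzene ring is ring A. The target is (4aS,9aR).

Assumption: the sense of induction in step 8 is not predicted here; of the quinine- and quinidine-derived pseudoenantiomeric thioureas, the one that delivers (R)-11 is used, and the configuration is secured on 11 before material is carried on.

Step 1
Reactants: 1 3-methoxy-4-nitrophenol
Product: 2 2-bromo-5-methoxy-4-nitrophenol
Conditions: NBS (1.0 equiv), MeCN, 0 → 23 °C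
Reagents that add atoms: N-bromosuccinimide, O=C1CCC(=O)N1Br
Why: Electrophilic aromatic bromination: OH and OMe both activate C6 (ortho to OH, para to OMe, meta to NO2), and the only other activated site lies between the two oxygen substituents and is more hindered, so one regioisomer should dominate.

Step 2
Reactants: 2 2-bromo-5-methoxy-4-nitrophenol
Product: 3 1-(benzyloxy)-2-bromo-5-methoxy-4-nitrobenzene
Conditions: BnBr, K2CO3, DMF, 23 °C
Reagents that add atoms: benzyl bromide, BrCc1ccccc1
Why: Williamson etherification of an acidic nitrophenoxide with a benzylic halide; the benzyl ether masks the future C5' phenol until step 11.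

Step 3
Reactants: 3 1-(benzyloxy)-2-bromo-5-methoxy-4-nitrobenzene
Product: 4 5-(benzyloxy)-4-bromo-7-methoxy-1H-indole
Conditions: CH2=CHMgBr (3.3 equiv), THF, −45 °C; aq. NH4Cl
Reagents that add atoms: vinylmagnesium bromide, C=C[Mg]Br
Why: Bartoli indole synthesis: the Grignard reagent reduces the nitro group to the nitrosoarene, a second equivalent gives the N-aryl-O-vinylhydroxylamine, and its [3,3]-sigmatropic shift, helped by the ortho methoxy group, attacks the free ortho carbon and builds the pyrrole ring with bromine at C4 and benzyloxy at C5; the aryl bromide should survive at this temperature.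

Step 4
Reactants: 4 5-(benzyloxy)-4-bromo-7-methoxy-1H-indole
Product: 5 5-(benzyloxy)-4-bromo-7-methoxy-1-tosyl-1H-indole
Conditions: NaH, TsCl, DMF, 0 → 23 °C
Reagents that add atoms: p-toluenesulfonyl chloride, Cc1ccc(cc1)S(=O)(=O)Cl
Why: N-Sulfonylation of the indolyl sodium salt; tosyl deactivates the ring A indole so that only the other indole is oxidised in step 7.

Step 5
Reactants: 5 5-(benzyloxy)-4-bromo-7-methoxy-1-tosyl-1H-indole; 6 1-Boc-indole-2-boronic acid
Product: 7 tert-butyl 2-[5-(benzyloxy)-7-methoxy-1-tosylindol-4-yl]indole-1-carboxylate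
Conditions: 6 (1.5 equiv), Pd(OAc)2 (5 mol%), SPhos (10 mol%), K3PO4, toluene/H2O, 70 °C
Reagents that add atoms: 1-Boc-indole-2-boronic acid (6), CC(C)(C)OC(=O)n1c(B(O)O)cc2ccccc12
Why: Suzuki–Miyaura coupling; the electron-rich biaryl phosphine SPhos permits oxidative addition to the ortho-substituted, electron-rich bromide and a coupling rate that competes with protodeboronation of the 2-indolylboronic acid.

Step 6
Reactants: 7 tert-butyl 2-[5-(benzyloxy)-7-methoxy-1-tosylindol-4-yl]indole-1-carboxylate
Product: 8 5-(benzyloxy)-4-(1H-indol-2-yl)-7-methoxy-1-tosylindole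
Conditions: TFA, CH2Cl2, 0 → 23 °C
Reagents that add atoms: none
Why: Acidolysis of the indole N-Boc carbamate (loss of the tert-butyl cation, then of CO2); benzyl ether and N-tosyl are stable to TFA at this temperature.

Step 7
Reactants: 8 5-(benzyloxy)-4-(1H-indol-2-yl)-7-methoxy-1-tosylindole
Product: 9 2-[5-(benzyloxy)-7-methoxy-1-tosylindol-4-yl]-3H-indol-3-one
Conditions: CuCl (10 mol%), TEMPO (10 mol%), O2 (1 atm), MeCN, 40 °C
Reagents that add atoms: dioxygen, O=O
Why: Aerobic oxidative dearomatisation of a 2-arylindole (C3 oxygenation to the 3-peroxy-3H-indole and dehydration) to the cyclic α-keto ketimine; the N–H indole is far more easily oxidised than the N-tosyl indole of ring A.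

Step 8
Reactants: 9 2-[5-(benzyloxy)-7-methoxy-1-tosylindol-4-yl]-3H-indol-3-one; 10 nitromethane
Product: 11 (R)-2-[5-(benzyloxy)-7-methoxy-1-tosylindol-4-yl]-2-(nitromethyl)indolin-3-one
Conditions: MeNO2 (10 equiv), cinchona-derived 3,5-bis(trifluoromethyl)phenyl thiourea (10 mol%), toluene, −20 °C
Reagents that add atoms: nitromethane (10), C[N+](=O)[O-]
Why: Catalytic asymmetric aza-Henry (nitro-Mannich) addition to a cyclic ketimine: the thiourea binds the α-keto imine by hydrogen bonds while the quinuclidine generates the nitronate, which is delivered to one face of C2 and sets the quaternary stereocentre C9a as R.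

Step 9
Reactants: 11 (R)-2-[5-(benzyloxy)-7-methoxy-1-tosylindol-4-yl]-2-(nitromethyl)indolin-3-one
Product: 12 (R)-2-(aminomethyl)-2-[5-(benzyloxy)-7-methoxy-1-tosylindol-4-yl]indolin-3-one
Conditions: Zn, AcOH, THF, 0 → 23 °C
Reagents that add atoms: none
Why: Dissolving-metal reduction of an aliphatic nitro group to the primary amine under acidic conditions, which suppress retro-aza-Henry cleavage and should leave the benzyl ether, the sulfonamide and the vinylogous-amide ketone untouched.

Step 10
Reactants: 12 (R)-2-(aminomethyl)-2-[5-(benzyloxy)-7-methoxy-1-tosylindol-4-yl]indolin-3-one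
Product: 14 (R)-2-{[benzyl(methyl)amino]methyl}-2-[5-(benzyloxy)-7-methoxy-1-tosylindol-4-yl]indolin-3-one, via N-benzyl secondary amine 13 (not isolated)
Conditions: PhCHO (1.05 equiv), NaBH(OAc)3, AcOH, ClCH2CH2Cl, 23 °C; then 37% aq. CH2O, NaBH(OAc)3, 23 °C
Reagents that add atoms: benzaldehyde, O=Cc1ccccc1; formaldehyde, C=O
Why: Two reductive aminations in one flask: the benzyl group introduced first leaves a secondary amine that can take up exactly one methyl group from formaldehyde, and NaBH(OAc)3 reduces iminium ions but not the ketone.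

Step 11
Reactants: 14 (R)-2-{[benzyl(methyl)amino]methyl}-2-[5-(benzyloxy)-7-methoxy-1-tosylindol-4-yl]indolin-3-one
Product: 15 (R)-2-(5-hydroxy-7-methoxy-1-tosylindol-4-yl)-2-[(methylamino)methyl]indolin-3-one
Conditions: H2 (1 atm), Pd(OH)2/C, AcOH, MeOH, 23 °C
Reagents that add atoms: none
Why: Catalytic hydrogenolysis cleaves the N-benzyl and the O-benzyl group in one operation, so the group that enforced monomethylation is removed together with the phenol protection.

Step 12
Reactants: 15 (R)-2-(5-hydroxy-7-methoxy-1-tosylindol-4-yl)-2-[(methylamino)methyl]indolin-3-one; 16 diethylphosphonoacetic acid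
Product: 17 (R)-2-(5-hydroxy-7-methoxy-1-tosylindol-4-yl)-2-{[N-methyl-2-(diethoxyphosphoryl)acetamido]methyl}indolin-3-one
Conditions: 16, EDC·HCl, HOBt, CH2Cl2, 0 → 23 °C (no added base)
Reagents that add atoms: diethylphosphonoacetic acid (16), CCOP(=O)(CC(=O)O)OCC
Why: Carbodiimide amide coupling through the HOBt ester, which should acylate the secondary amine much faster than the hindered, un-ionised phenol.

Step 13
Reactants: 17 (R)-2-(5-hydroxy-7-methoxy-1-tosylindol-4-yl)-2-{[N-methyl-2-(diethoxyphosphoryl)acetamido]methyl}indolin-3-one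
Product: 19 (4aS,9aR) N1'-tosyl C3-lactam propellane (target skeleton without the C3' dimethylaminomethyl group), via C4=C4a unsaturated lactam phenol 18 (not isolated)
Conditions: LiCl, DBU, MeCN, 23 → 60 °C
Reagents that add atoms: none
Why: Under Masamune–Roush conditions the lithium-chelated phosphonate carbanion should add to the C4a ketone (6-exo-trig, the tertiary amide holding C4 within reach) and collapse through the oxaphosphetane with loss of diethyl phosphate to the unsaturated δ-lactam 18, an intramolecular Horner–Wadsworth–Emmons olefination of the kind used for unsaturated lactams. The C5' phenoxide, carried by the aryl group on C9a directly over the new alkene, should then add 5-exo-trig to the β-carbon C4a, and protonated DBU quenches the lactam enolate at C4; this is an intramolecular oxa-Michael closure as in syntheses of 2,2-disubstituted dihydrobenzofurans. C4a is the only new stereocentre and is dictated by C9a: oxygen can reach C4a only from the face that bears the aryl group, so only the cis-fused (4aS) propellane can close. The step needs a base that ionises the phenol and the phosphonate but not N9–H, whose anion would deactivate the vinylogous-amide ketone; the acidity gap and Li+ activation of the carbonyl should secure this. The order of events is fixed because C4a becomes a Michael acceptor only after olefination, and the N1' tosyl group keeps ring A from acting as a carbon nucleophile.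

Step 14
Reactants: 19 (4aS,9aR) N1'-tosyl C3-lactam propellane
Product: 20 (4aS,9aR) N1'-tosyl N2-methylpiperidine propellane
Conditions: AlH3·NMe2Et, THF, 0 °C
Reagents that add atoms: none
Why: Alane reduction of a tertiary lactam to the amine (hydride addition, collapse to the iminium ion, second hydride); the neutral electrophilic hydride avoids basic conditions that could open the ring by retro-oxa-Michael reaction, and the sulfonamide and aryl ethers should survive at 0 °C.

Step 15
Reactants: 20 (4aS,9aR) N1'-tosyl N2-methylpiperidine propellane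
Product: 21 (4aS,9aR) N1'-H propellane (target lacking the C3' dimethylaminomethyl group)
Conditions: Mg, MeOH, 23 °C (sonication)
Reagents that add atoms: none
Why: Single-electron reductive cleavage of the indole N–S bond by Mg in methanol, a standard desulfonylation that should not affect amines, aryl ethers or the indoline.

Step 16
Reactants: 21 (4aS,9aR) N1'-H propellane
Product: 22 target CNP0318114.2
Conditions: dimethylmethyleneiminium iodide, CH2Cl2/MeCN, 23 °C; aq. NaHCO3
Reagents that add atoms: dimethylmethyleneiminium iodide, C=[N+](C)C.[I-]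
Why: Mannich aminomethylation (gramine formation) with a preformed iminium salt at C3', the most nucleophilic carbon of the electron-rich ring A indole; N9 is a hindered N-aryl amine whose aminal, if formed, should revert on aqueous work-up.

Compound list

1 | 3-methoxy-4-nitrophenol | COc1cc(O)ccc1[N+](=O)[O-] | starting material
2 | 2-bromo-5-methoxy-4-nitrophenol | COc1cc(O)c(Br)cc1[N+](=O)[O-] | intermediate
3 | 1-(benzyloxy)-2-bromo-5-methoxy-4-nitrobenzene | COc1cc(OCc2ccccc2)c(Br)cc1[N+](=O)[O-] | intermediate
4 | 5-(benzyloxy)-4-bromo-7-methoxy-1H-indole | COc1cc(OCc2ccccc2)c(Br)c2cc[nH]c12 | intermediate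
5 | 5-(benzyloxy)-4-bromo-7-methoxy-1-tosyl-1H-indole | COc1cc(OCc2ccccc2)c(Br)c2ccn(S(=O)(=O)c3ccc(C)cc3)c12 | intermediate
6 | 1-Boc-indole-2-boronic acid | CC(C)(C)OC(=O)n1c(B(O)O)cc2ccccc12 | starting material
7 | tert-butyl 2-[5-(benzyloxy)-7-methoxy-1-tosylindol-4-yl]indole-1-carboxylate | COc1cc(OCc2ccccc2)c(-c2cc3ccccc3n2C(=O)OC(C)(C)C)c2ccn(S(=O)(=O)c3ccc(C)cc3)c12 | intermediate
8 | 5-(benzyloxy)-4-(1H-indol-2-yl)-7-methoxy-1-tosylindole | COc1cc(OCc2ccccc2)c(-c2cc3ccccc3[nH]2)c2ccn(S(=O)(=O)c3ccc(C)cc3)c12 | intermediate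
9 | 2-[5-(benzyloxy)-7-methoxy-1-tosylindol-4-yl]-3H-indol-3-one | COc1cc(OCc2ccccc2)c(C2=Nc3ccccc3C2=O)c2ccn(S(=O)(=O)c3ccc(C)cc3)c12 | intermediate
10 | nitromethane | C[N+](=O)[O-] | starting material
11 | (R)-2-[5-(benzyloxy)-7-methoxy-1-tosylindol-4-yl]-2-(nitromethyl)indolin-3-one | COc1cc(OCc2ccccc2)c(c2ccn(S(=O)(=O)c3ccc(C)cc3)c12)[C@@]1(C[N+](=O)[O-])C(=O)c2ccccc2N1 | intermediate
12 | (R)-2-(aminomethyl)-2-[5-(benzyloxy)-7-methoxy-1-tosylindol-4-yl]indolin-3-one | COc1cc(OCc2ccccc2)c(c2ccn(S(=O)(=O)c3ccc(C)cc3)c12)[C@@]1(CN)C(=O)c2ccccc2N1 | intermediate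
13 | (R)-2-[(benzylamino)methyl]-2-[5-(benzyloxy)-7-methoxy-1-tosylindol-4-yl]indolin-3-one (formed in the flask, not isolated) | COc1cc(OCc2ccccc2)c(c2ccn(S(=O)(=O)c3ccc(C)cc3)c12)[C@@]1(CNCc2ccccc2)C(=O)c2ccccc2N1 | intermediate
14 | (R)-2-{[benzyl(methyl)amino]methyl}-2-[5-(benzyloxy)-7-methoxy-1-tosylindol-4-yl]indolin-3-one | COc1cc(OCc2ccccc2)c(c2ccn(S(=O)(=O)c3ccc(C)cc3)c12)[C@@]1(CN(C)Cc2ccccc2)C(=O)c2ccccc2N1 | intermediate
15 | (R)-2-(5-hydroxy-7-methoxy-1-tosylindol-4-yl)-2-[(methylamino)methyl]indolin-3-one | COc1cc(O)c(c2ccn(S(=O)(=O)c3ccc(C)cc3)c12)[C@@]1(CNC)C(=O)c2ccccc2N1 | intermediate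
16 | diethylphosphonoacetic acid | CCOP(=O)(CC(=O)O)OCC | starting material
17 | (R)-2-(5-hydroxy-7-methoxy-1-tosylindol-4-yl)-2-{[N-methyl-2-(diethoxyphosphoryl)acetamido]methyl}indolin-3-one | COc1cc(O)c(c2ccn(S(=O)(=O)c3ccc(C)cc3)c12)[C@@]1(CN(C)C(=O)CP(=O)(OCC)OCC)C(=O)c2ccccc2N1 | intermediate
18 | (9aR)-9a-(5-hydroxy-7-methoxy-1-tosylindol-4-yl)-2-methyl-1,2,9,9a-tetrahydro-3H-pyrido[3,4-b]indol-3-one, the C4=C4a unsaturated lactam (formed in the flask, not isolated) | COc1cc(O)c(c2ccn(S(=O)(=O)c3ccc(C)cc3)c12)[C@@]12CN(C)C(=O)C=C1c1ccccc1N2 | intermediate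
19 | (4aS,9aR) N1'-tosyl C3-lactam propellane: 2-methyl-3-oxo-hexahydro-β-carboline with C9a bonded to C4' and C4a bonded through oxygen to C5' of 7'-methoxy-1'-tosylindole, N9–H free | COc1cc2c(c3ccn(S(=O)(=O)c4ccc(C)cc4)c13)[C@@]13CN(C)C(=O)C[C@]1(O2)c1ccccc1N3 | intermediate
20 | (4aS,9aR) N1'-tosyl N2-methylpiperidine propellane (19 with C3 as CH2) | COc1cc2c(c3ccn(S(=O)(=O)c4ccc(C)cc4)c13)[C@@]13CN(C)CC[C@]1(O2)c1ccccc1N3 | intermediate
21 | (4aS,9aR) N1'-H propellane (20 without tosyl) | COc1cc2c(c3cc[nH]c13)[C@@]13CN(C)CC[C@]1(O2)c1ccccc1N3 | intermediate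
22 | CNP0318114.2, (4aS,9aR), with the C3' dimethylaminomethyl group | COc1cc2c(c3c(CN(C)C)c[nH]c13)[C@@]13CN(C)CC[C@]1(O2)c1ccccc1N3 | target

Total steps: 16. Longest linear sequence: 16 steps (1 to 22); compounds 6, 10 and 16 enter as single building blocks.

Steps most likely to fail

Step 13. The phosphonate carbanion may add only reversibly to a ketone whose electrophilicity is lowered by conjugation with N9, so that olefination stalls. Alternatively, the phenoxide addition to the N9-conjugated β-carbon may stop short and leave the open lactam 18. The fallback sets out from 15 and returns at 19; it forms C4–C4a by an irreversible aldol-type addition and O–C4a by cation capture. Bromoacetyl bromide with aqueous NaHCO3 in CH2Cl2 at 0 °C should acylate the amine of 15 to (R)-2-{[(bromoacetyl)(methyl)amino]methyl}-2-(5-hydroxy-7-methoxy-1-tosylindol-4-yl)indolin-3-one F1. After conversion of the phenol into its lithium phenoxide (LiHMDS, 1 equiv, −78 °C), so that no acidic O–H quenches the enolate, SmI2 in THF should generate the samarium amide enolate. Its intramolecular Reformatsky-type addition to the C4a ketone should give the 4a-hydroxy δ-lactam F2. CSA in CH2Cl2 should then ionise the tertiary benzylic alcohol to the N9-stabilised C4a cation, which the C5' phenol captures from the only accessible face to give 19. Any 18 recovered from step 13 should converge on 19 under the same acid treatment.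

Step 8. The nitronate has to attack a ketimine carbon flanked by a 2,6-disubstituted aryl group, so conversion may be slow, facial discrimination by the catalyst may be poor, and the adduct can revert by retro-aza-Henry cleavage. The fallback sets out from 9 and returns at 11 without relying on catalyst control. Nitromethane with catalytic Et3N should give the racemic 2-[5-(benzyloxy)-7-methoxy-1-tosylindol-4-yl]-2-(nitromethyl)indolin-3-one F3. This is resolved by preparative chromatography on a polysaccharide chiral stationary phase; the (R)-enantiomer is 11 and the (S)-enantiomer of 11 F4 is set aside.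

Step 7. The oxidation may not stop at the ketimine: the electrophilic product can take up water or a second oxygen atom, the C2–C3 bond can be cleaved, and the dialkoxy ring A can be attacked by the oxidant. The fallback sets out from 5 and returns at 9; it builds the indol-3-one ring instead of oxidising an indole. Sonogashira coupling of 5 with 1-ethynyl-2-nitrobenzene (PdCl2(PPh3)2, CuI, Et3N, 70 °C) should give 5-(benzyloxy)-7-methoxy-4-[(2-nitrophenyl)ethynyl]-1-tosylindole F5. AuBr3-catalysed cycloisomerisation, in which a nitro oxygen adds to the activated alkyne, should give the isatogen 2-[5-(benzyloxy)-7-methoxy-1-tosylindol-4-yl]-3H-indol-3-one 1-oxide F6. PPh3 in toluene at 80 °C should deoxygenate this nitrone to 9.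

Further compounds

F1 | step 13 | (R)-2-{[(bromoacetyl)(methyl)amino]methyl}-2-(5-hydroxy-7-methoxy-1-tosylindol-4-yl)indolin-3-one | COc1cc(O)c(c2ccn(S(=O)(=O)c3ccc(C)cc3)c12)[C@@]1(CN(C)C(=O)CBr)C(=O)c2ccccc2N1
F2 | step 13 | (9aR)-4a-hydroxy-9a-(5-hydroxy-7-methoxy-1-tosylindol-4-yl)-2-methyl-1,2,4,4a,9,9a-hexahydro-3H-pyrido[3,4-b]indol-3-one, C4a configuration immaterial | COc1cc(O)c(c2ccn(S(=O)(=O)c3ccc(C)cc3)c12)[C@@]12CN(C)C(=O)CC1(O)c1ccccc1N2
F3 | step 8 | racemic 2-[5-(benzyloxy)-7-methoxy-1-tosylindol-4-yl]-2-(nitromethyl)indolin-3-one | COc1cc(OCc2ccccc2)c(c2ccn(S(=O)(=O)c3ccc(C)cc3)c12)C1(C[N+](=O)[O-])C(=O)c2ccccc2N1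
F4 | step 8 | (S)-2-[5-(benzyloxy)-7-methoxy-1-tosylindol-4-yl]-2-(nitromethyl)indolin-3-one | COc1cc(OCc2ccccc2)c(c2ccn(S(=O)(=O)c3ccc(C)cc3)c12)[C@]1(C[N+](=O)[O-])C(=O)c2ccccc2N1
F5 | step 7 | 5-(benzyloxy)-7-methoxy-4-[(2-nitrophenyl)ethynyl]-1-tosylindole | COc1cc(OCc2ccccc2)c(C#Cc2ccccc2[N+](=O)[O-])c2ccn(S(=O)(=O)c3ccc(C)cc3)c12
F6 | step 7 | 2-[5-(benzyloxy)-7-methoxy-1-tosylindol-4-yl]-3H-indol-3-one 1-oxide | COc1cc(OCc2ccccc2)c(C2=[N+]([O-])c3ccccc3C2=O)c2ccn(S(=O)(=O)c3ccc(C)cc3)c12
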